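The route rests on taking the benzenoid ring apart. That ring is locally symmetric, with bromine on both C5 and C6 and hydrogen on both C4 and C7. A symmetric disubstituted alkyne can therefore deliver C5–C6, while a diyne delivers C7a≡C7 and C3a≡C4, held together by the chain N1–C2–C3. A single cobalt-catalysed [2+2+2] cycloaddition makes C3a–C7a, C4–C5 and C6–C7. It closes the five-membered nitrogen ring and the benzene ring at once and leaves trimethylsilyl groups on C5 and C6 as stand-ins for bromine. The precursor is open-chain methyl N-ethynyl-N-(but-3-ynyl)carbamate, whose carbamate steadies the ynamide, moderates the bromination and ends as the N-methyl group.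

Key step: step 5

Assumption: indole numbering (N1, C2, C3, C3a, C4 to C7, C7a) is applied to every compound, the open-chain ones included, and but-3-yn-1-amine is taken as the free base.

Step 1
Reactants: 1 but-3-yn-1-amine; 2 methyl chloroformate
Product: 3 methyl but-3-yn-1-ylcarbamate
Conditions: NaHCO3 (2 equiv), CH2Cl2/H2O, 0 °C → rt
Reagents that add atoms: none
Why: Schotten–Baumann N-acylation of a primary amine with a chloroformate is fast and chemoselective, and the terminal alkyne is only a spectator.

Step 2
Reactants: 3 methyl but-3-yn-1-ylcarbamate
Product: 5 methyl [4-(triisopropylsilyl)but-3-yn-1-yl]carbamate, via dilithiated carbamate 4 (not isolated)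
Conditions: n-BuLi (2.1 equiv), THF, −78 °C; TIPSCl (1.05 equiv), −78 °C → rt; H2O
Reagents that add atoms: chlorotriisopropylsilane (TIPSCl), CC(C)[Si](Cl)(C(C)C)C(C)C
Why: Double deprotonation (N–H, then C(sp)–H) followed by C-silylation of the lithium acetylide should place the bulky silane on carbon only, the hindered N-lithiocarbamate returning as N–H on quench, and TIPS is preferred to TMS because it withstands K3PO4 and the water of crystallisation of the copper salt at 80 °C in step 3.

Step 3
Reactants: 5 methyl [4-(triisopropylsilyl)but-3-yn-1-yl]carbamate; 6 (bromoethynyl)triisopropylsilane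
Product: 7 methyl [4-(triisopropylsilyl)but-3-yn-1-yl][(triisopropylsilyl)ethynyl]carbamate
Conditions: CuSO4·5H2O (10 mol %), 1,10-phenanthroline (20 mol %), K3PO4 (2 equiv), toluene, 80 °C
Reagents that add atoms: none
Why: Copper-catalysed N-alkynylation of a carbamate with a bromoalkyne (Ullmann-type C(sp)–N coupling) is established for acyclic carbamates and silylated bromoacetylenes, and with no free C(sp)–H in either partner Cadiot–Chodkiewicz and Glaser couplings are shut off.

Step 4
Reactants: 7 methyl [4-(triisopropylsilyl)but-3-yn-1-yl][(triisopropylsilyl)ethynyl]carbamate
Product: 8 methyl but-3-yn-1-yl(ethynyl)carbamate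
Conditions: TBAF (2.3 equiv, 1 M in wet THF), THF, 0 °C → rt; used promptly
Reagents that add atoms: none
Why: Fluoride-mediated protodesilylation cleaves both C(sp)–Si bonds in one operation with water in the reagent as proton source, and the methyl carbamate and the terminal ynamide tolerate these brief, mild conditions.

Step 5
Reactants: 8 methyl but-3-yn-1-yl(ethynyl)carbamate; 9 bis(trimethylsilyl)acetylene
Product: 11 methyl 5,6-bis(trimethylsilyl)indoline-1-carboxylate, via cobaltacyclopentadiene 10 (not isolated)
Conditions: CpCo(CO)2 (10 mol %), neat degassed 9 (ca. 40 equiv), reflux (ca. 135 °C), hν (visible lamp), 8 added by syringe pump over 12 h, Ar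
Reagents that add atoms: none
Why: Heat and light strip CO from CpCo(CO)2, the resulting monovalent CpCo fragment binds both C≡C units of 8 and couples them oxidatively to the trivalent cobaltacyclopentadiene 10 (C3a–C7a formed), after which 9 coordinates, adds across the two Co–C bonds by insertion or [4+2] addition, and the arene leaves by reductive elimination (C4–C5 and C6–C7 formed) with return of monovalent cobalt. The closest known reaction types are the CpCo(CO)2-catalysed cocyclisation of α,ω-diynes with bis(trimethylsilyl)acetylene to ortho-disilylated benzocycloalkenes and the metal-catalysed [2+2+2] cycloaddition of N-ethynyl-N-(but-3-ynyl) amides with alkynes to indolines. The five-membered ring N1–C2–C3–C3a–C7a closes in the oxidative coupling, as the ring fused to the metallacycle that a three-atom tether makes easy, and the six-membered ring closes in the final C–C reductive elimination. No stereocentre is formed. The selectivity needed is cross-cycloaddition over self-oligomerisation of 8: 9 is too crowded to trimerise, so it can serve as solvent and outnumber 8, which the syringe pump keeps at trace concentration, and the carbamate tempers the ynamide enough for it to survive until it meets cobalt. Regiochemistry is not an issue, because 9 is symmetric and the tether fixes the orientation of the diyne, so silicon can only end up on C5 and C6 and hydrogen on C4 and C7.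

Step 6
Reactants: 11 methyl 5,6-bis(trimethylsilyl)indoline-1-carboxylate
Product: 13 methyl 5,6-dibromoindoline-1-carboxylate, via 5-bromo-6-silyl carbamate 12 (not isolated)
Conditions: Br2 (2.4 equiv), pyridine (0.3 equiv), CH2Cl2, 0 °C → reflux, dark; aq Na2S2O3
Reagents that add atoms: bromine, BrBr
Why: In this electrophilic ipso-bromodesilylation, attack at a silicon-bearing carbon gives an arenium ion stabilised by the β-silicon effect and eases the crowding of the two adjacent silyl groups, C5 (para to the carbamate nitrogen) reacting first to 12 and C6 (para to the C3a alkyl branch) second, while the acylated nitrogen keeps C7 and the saturated C2–C3 unit quiet and pyridine scavenges traces of HBr that would cause protodesilylation.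

Step 7
Reactants: 13 methyl 5,6-dibromoindoline-1-carboxylate
Product: 14 5,6-dibromo-1-methylindoline
Conditions: AlH3·NMe2Et (3 equiv, 0.5 M in toluene), THF, 0 °C → 40 °C; Na2SO4·10H2O
Reagents that add atoms: none
Why: In this carbamate-to-N-methyl reduction alane adds hydride to the carbamate carbonyl and, as a Lewis acid, assists loss of both oxygen substituents so that the carbonyl carbon ends as N–CH3, and as an electrophilic hydride it leaves alone the aryl bromides that LiAlH4 would endanger.

Step 8
Reactants: 14 5,6-dibromo-1-methylindoline
Product: 15 5,6-dibromo-1-methyl-1H-indole
Conditions: DDQ (1.05 equiv), toluene, 0 °C → rt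
Reagents that add atoms: none
Why: DDQ dehydrogenation of an N-alkylindoline proceeds by hydride transfer from C2 next to the donor nitrogen and loss of a C3 proton, is driven by aromatisation to the indole, and does not touch aryl bromides.

Step 9
Reactants: 15 5,6-dibromo-1-methyl-1H-indole
Product: 16 3,5,6-tribromo-1-methyl-1H-indole (target)
Conditions: NBS (1.0 equiv), DMF, 0 °C, dark
Reagents that add atoms: N-bromosuccinimide (NBS), O=C1CCC(=O)N1Br
Why: Electrophilic aromatic substitution of an N-alkylindole goes to C3, its most nucleophilic position, the benzenoid ring is deactivated by two bromines, and one equivalent at low temperature should prevent further bromination at C2.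

Compound list
1 | but-3-yn-1-amine | C#CCCN | starting material
2 | methyl chloroformate | COC(=O)Cl | starting material
3 | methyl but-3-yn-1-ylcarbamate | C#CCCNC(=O)OC | intermediate
4 | dilithiated carbamate (N,C-dilithio derivative of 3; not isolated) | [Li]C#CCCN([Li])C(=O)OC | intermediate
5 | methyl [4-(triisopropylsilyl)but-3-yn-1-yl]carbamate | COC(=O)NCCC#C[Si](C(C)C)(C(C)C)C(C)C | intermediate
6 | (bromoethynyl)triisopropylsilane | CC(C)[Si](C#CBr)(C(C)C)C(C)C | starting material
7 | methyl [4-(triisopropylsilyl)but-3-yn-1-yl][(triisopropylsilyl)ethynyl]carbamate | COC(=O)N(CCC#C[Si](C(C)C)(C(C)C)C(C)C)C#C[Si](C(C)C)(C(C)C)C(C)C | intermediate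
8 | methyl but-3-yn-1-yl(ethynyl)carbamate | C#CCCN(C#C)C(=O)OC | intermediate
9 | bis(trimethylsilyl)acetylene | C[Si](C)(C)C#C[Si](C)(C)C | starting material
10 | cyclopentadienylcobaltacyclopentadiene fused to the N-methoxycarbonylpyrrolidine ring, Co bound to C4 and C7 (Cp drawn sigma-bound in the SMILES; not isolated) | COC(=O)N1CCC2=C[Co](C3C=CC=C3)C=C12 | intermediate
11 | methyl 5,6-bis(trimethylsilyl)indoline-1-carboxylate | COC(=O)N1CCc2cc([Si](C)(C)C)c([Si](C)(C)C)cc21 | intermediate
12 | methyl 5-bromo-6-(trimethylsilyl)indoline-1-carboxylate (not isolated) | COC(=O)N1CCc2cc(Br)c([Si](C)(C)C)cc21 | intermediate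
13 | methyl 5,6-dibromoindoline-1-carboxylate | COC(=O)N1CCc2cc(Br)c(Br)cc21 | intermediate
14 | 5,6-dibromo-1-methylindoline | CN1CCc2cc(Br)c(Br)cc21 | intermediate
15 | 5,6-dibromo-1-methyl-1H-indole | Cn1ccc2cc(Br)c(Br)cc21 | intermediate
16 | 3,5,6-tribromo-1-methyl-1H-indole | Cn1cc(Br)c2cc(Br)c(Br)cc21 | target

Total step count: 9. Longest linear sequence: 9 (steps 1 to 9, from but-3-yn-1-amine).

Steps most likely to fail

1. Step 5.
   - The diyne may oligomerise with itself faster than the crowded alkyne enters the metallacycle.
   - The terminal ynamide may decay under heat and light before it reaches cobalt.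
   - The catalyst may be drained into an inert cyclobutadiene complex.

   The fallback gives up the cycloaddition for directed electrophilic substitution on a preformed indoline. It sets out from 2, which acylates bought 6-bromoindoline F1 (NaHCO3, CH2Cl2/H2O, 0 °C) to methyl 6-bromoindoline-1-carboxylate F2. NBS in DMF at room temperature should then brominate C5, the position para to the carbamate nitrogen and ortho to the bromine already present, C7 being shielded by the carbamate. This comes back to the route at 13.

2. Step 7.
   - The tetrahedral adduct may collapse by C–N scission, which strips the whole carbamate instead of reducing it.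
   - Prolonged exposure to hydride may cause hydrodebromination.

   The fallback separates removal of the carbamate from introduction of the methyl group. It sets out from 13: KOH in aqueous ethanol at reflux hydrolyses the carbamate to 5,6-dibromoindoline F3. Reductive amination with aqueous formaldehyde and NaBH(OAc)3 in 1,2-dichloroethane, a hydride too mild to touch aryl bromides, then comes back to the route at 14.

3. Step 6.
   - The reaction may stall after the first substitution, once the ring is deactivated by bromine.
   - Protodesilylation by adventitious HBr may erase the placeholder at C6.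
   - C–H bromination at C7 may compete.

   The fallback uses a stronger electrophile for the ipso substitution and then swaps the halogen. It sets out from 11: ICl (2.2 equiv) in CH2Cl2 at 0 °C should replace both silyl groups to give methyl 5,6-diiodoindoline-1-carboxylate F4. Copper-mediated aromatic halogen exchange with excess CuBr in DMF at 140 °C then comes back to the route at 13. The exchange runs from iodide to bromide because CuI is the more stable copper monohalide.

Further compounds
F1 | step 5 | 6-bromoindoline (bought) | Brc1ccc2c(c1)NCC2
F2 | step 5 | methyl 6-bromoindoline-1-carboxylate | COC(=O)N1CCc2ccc(Br)cc21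
F3 | step 7 | 5,6-dibromoindoline | Brc1cc2c(cc1Br)NCC2
F4 | step 6 | methyl 5,6-diiodoindoline-1-carboxylate | COC(=O)N1CCc2cc(I)c(I)cc21
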